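## Retrosynthetic overview

1. Target 15 ⇒ all-cis ketol acetonide 14. The C2=C3 alkene comes from E1cB loss of a β-oxygen at C3, which mirrors the reduce-then-dehydrate editing of the polyketide chain.
2. 14 ⇒ acyclic keto enolate 13 by cutting C6–C5. This is the C2→C7 aldol that closes the ring of fatty-acyl-primed tetraketides (cardanol/alkylquinol family). Here it is stopped at the tertiary carbinol, before the aromatising dehydration.
3. 13 ⇒ C17 Grignard 11 + exocyclic enol lactone 10. One acyl transfer attaches the chain, unmasks the ketone and releases the regiodefined methyl-ketone enolate.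
4. 10 ⇒ 2-deoxy-L-ribose 6, which supplies C4 and the cis-diol (acetonide, C1 homologation to the alkyne, oxidation, 6-exo-dig lactonisation). 11 ⇒ (E)-hex-3-en-1-ol 1 + 1,11-dibromoundecane 3.
5. Ring order: dioxolane (temporary) → δ-enol lactone (temporary) → cyclohexenone. The cyclohexenone is the only ring of 15 and forms last. Both helper rings are destroyed in the same flask.

Assumption: the SMILES is read as (4R,5S), a cis-4,5-diol carrying a (14E)-heptadec-14-enyl chain. 2-Deoxy-L-ribose is taken as a bulk commercial sugar (L-nucleoside manufacture).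

## Route

Step 1
Reactants: 1 (E)-hex-3-en-1-ol
Product: 2 (E)-1-bromohex-3-ene
Conditions: CBr4, PPh3, CH2Cl2, 0 °C
Reagents that add atoms: carbon tetrabromide, BrC(Br)(Br)Br
Why: Appel reaction; SN2 at the primary carbinol under neutral conditions leaves the (E)-alkene untouched.

Step 2
Reactants: 2 (E)-1-bromohex-3-ene; 3 1,11-dibromoundecane
Product: 5 (3E)-17-bromoheptadec-3-ene, via (E)-hex-3-enylmagnesium bromide 4 (not isolated)
Conditions: Mg, THF, rt; then 3 (3 equiv), Li2CuCl4 (3 mol %), THF, −10 to 0 °C
Reagents that add atoms: none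
Why: Kochi-type copper-catalysed sp3–sp3 Grignard cross-coupling; the excess dibromide (recovered by distillation) enforces mono-alkylation and the remote (E)-alkene is not involved.

Step 3
Reactants: 6 2-deoxy-L-ribose
Product: 7 3,4-O-isopropylidene-2-deoxy-L-ribopyranose (anomer mixture)
Conditions: 2-methoxypropene, PPTS (cat.), DMF, 0 °C
Reagents that add atoms: 2-methoxypropene, C=C(C)OC
Why: Kinetic transacetalisation picks the cis-3,4-diol of the pyranose form; no stereocentre is touched, and sugar C4 becomes C4 of the target.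

Step 4
Reactants: 7 3,4-O-isopropylidene-2-deoxy-L-ribopyranose
Product: 8 [(4S,5R)-2,2-dimethyl-5-(prop-2-yn-1-yl)-1,3-dioxolan-4-yl]methanol
Conditions: MeC(O)C(N2)P(O)(OMe)2, K2CO3, MeOH, rt
Reagents that add atoms: dimethyl (1-diazo-2-oxopropyl)phosphonate, CC(=O)C(=[N+]=[N-])P(=O)(OC)OC
Why: Seyferth–Gilbert homologation (Ohira–Bestmann variant) on the open-chain aldehyde tautomer of the lactol; it adds the carbon that becomes ring C6 and frees the primary alcohol.

Step 5
Reactants: 8 [(4S,5R)-2,2-dimethyl-5-(prop-2-yn-1-yl)-1,3-dioxolan-4-yl]methanol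
Product: 9 (4R,5R)-2,2-dimethyl-5-(prop-2-yn-1-yl)-1,3-dioxolane-4-carboxylic acid
Conditions: TEMPO (cat.), PhI(OAc)2 (2.2 equiv), MeCN–H2O, rt
Reagents that add atoms: water, O
Why: TEMPO/oxoammonium oxidation goes through the aldehyde hydrate to the acid under near-neutral conditions, so the α-alkoxy centre, the acetonide and the alkyne survive.

Step 6
Reactants: 9 (4R,5R)-2,2-dimethyl-5-(prop-2-yn-1-yl)-1,3-dioxolane-4-carboxylic acid
Product: 10 (3aR,7aR)-2,2-dimethyl-6-methylidenetetrahydro-4H-[1,3]dioxolo[4,5-c]pyran-4-one (cis-fused exocyclic enol lactone)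
Conditions: AuCl (5 mol %), K2CO3 (10 mol %), MeCN, rt
Reagents that add atoms: none
Why: Gold(I)-catalysed 6-exo-dig cycloisomerisation of a 5-alkynoic acid (anti carboxylate attack, then protodeauration); the cis-dioxolane holds the two ends close together.

Step 7
Reactants: 5 (3E)-17-bromoheptadec-3-ene; 10 (3aR,7aR)-2,2-dimethyl-6-methylidenetetrahydro-4H-[1,3]dioxolo[4,5-c]pyran-4-one
Product: 15 (4R,5S)-5-[(14E)-heptadec-14-en-1-yl]-4,5-dihydroxycyclohex-2-en-1-one, via C17 Grignard reagent 11 (not isolated), via tetrahedral hemiketal alkoxide 12 (not isolated), via acyclic keto enolate 13 (not isolated), via bicyclic aldolate 14 (not isolated)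
Conditions: 5, Mg, THF; add over 1 h (1.05 equiv) to 10, Et2O–THF, −78 °C; warm to −30 °C; DBU (1.5 equiv), −30 to 0 °C; aq NH4Cl
Reagents that add atoms: none
Why: Proposed new method: 11 adds to the α-alkoxy-chelated lactone carbonyl to give 12, which should persist at −78 °C (as aldonolactone adducts do) until the Grignard is consumed; on warming 12 expels the ring oxygen as the regiodefined CH2=C(OMgBr) enolate beside the newly formed ketone (13), so the polyketide-type C6→C5 aldol closes the carbocycle at once; Mg2+ bridging the C5 carbonyl oxygen and the C4 dioxolane oxygen keeps O5 synclinal to O4 while the C17 chain goes equatorial, which sets (5S) with 5-O cis to 4-O (axial–equatorial–axial O3/O4/O5 magnesium site in 14), and reversibility of the aldol funnels material the same way; DBU/Mg2+ soft enolisation toward C2 then expels the axial C3–O bond of the cis-fused acetonide (E1cB), the resulting hemiketal loses acetone, and the tertiary oxygen cannot leave because it remains a magnesium alkoxide; closest known reaction types are the Fujimoto–Belleau reaction (Grignard + enol lactone → 1,5-diketone → aldol), the aldol carbocyclisation of 1-deoxy-2,6-diuloses, and the base-induced β-elimination of cis-fused acetonides in quinic-acid-derived cyclohexanones.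

## Compound list

1 | (E)-hex-3-en-1-ol | CC/C=C/CCO | starting material
2 | (E)-1-bromohex-3-ene | CC/C=C/CCBr | intermediate
3 | 1,11-dibromoundecane | BrCCCCCCCCCCCBr | starting material
4 | (E)-hex-3-enylmagnesium bromide | CC/C=C/CC[Mg]Br | intermediate
5 | (3E)-17-bromoheptadec-3-ene | CC/C=C/CCCCCCCCCCCCCBr | intermediate
6 | 2-deoxy-L-ribose, (3R,4S), drawn open-chain | O=CC[C@@H](O)[C@@H](O)CO | starting material
7 | 3,4-O-isopropylidene-2-deoxy-L-ribopyranose (anomer mixture) | OC1C[C@H]2OC(C)(C)O[C@H]2CO1 | intermediate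
8 | [(4S,5R)-2,2-dimethyl-5-(prop-2-yn-1-yl)-1,3-dioxolan-4-yl]methanol | C#CC[C@H]1OC(C)(C)O[C@H]1CO | intermediate
9 | (4R,5R)-2,2-dimethyl-5-(prop-2-yn-1-yl)-1,3-dioxolane-4-carboxylic acid | C#CC[C@H]1OC(C)(C)O[C@H]1C(=O)O | intermediate
10 | (3aR,7aR)-2,2-dimethyl-6-methylidenetetrahydro-4H-[1,3]dioxolo[4,5-c]pyran-4-one | C=C1C[C@H]2OC(C)(C)O[C@H]2C(=O)O1 | intermediate
11 | (14E)-heptadec-14-en-1-ylmagnesium bromide | CC/C=C/CCCCCCCCCCCCC[Mg]Br | intermediate
12 | bromomagnesium hemiketal alkoxide from addition of 11 to C4 of 10 (new centre undefined) | CC/C=C/CCCCCCCCCCCCCC1(O[Mg]Br)OC(=C)C[C@H]2OC(C)(C)O[C@@H]12 | intermediate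
13 | bromomagnesium terminal (CH2=C–O) enolate of (15E)-1-[(4R,5R)-2,2-dimethyl-5-(2-oxopropyl)-1,3-dioxolan-4-yl]octadec-15-en-1-one | CC/C=C/CCCCCCCCCCCCCC(=O)[C@@H]1OC(C)(C)O[C@@H]1CC(=C)O[Mg]Br | intermediate
14 | bromomagnesium alkoxide of (3aR,7S,7aR)-7-[(14E)-heptadec-14-en-1-yl]-7-hydroxy-2,2-dimethylhexahydro-1,3-benzodioxol-5-one (three oxygens all cis) | CC/C=C/CCCCCCCCCCCCC[C@]1(O[Mg]Br)CC(=O)C[C@H]2OC(C)(C)O[C@@H]12 | intermediate
15 | (4R,5S)-5-[(14E)-heptadec-14-en-1-yl]-4,5-dihydroxycyclohex-2-en-1-one | CC/C=C/CCCCCCCCCCCCC[C@]1(O)CC(=O)C=C[C@H]1O | target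

## Step count and risks

Total steps: 7. Longest linear sequence: 5 (6 → 7 → 8 → 9 → 10 → 15). The chain branch is 1 → 2 → 5 and joins at step 7.

**Step 7, most likely to fail.** Three things can go wrong:
- If 12 collapses while Grignard is still present, 11 can add to the ketone of 13 or 14.
- Chelate control at C5 may be incomplete.
- Prolonged base can drive aromatisation to the alkylhydroquinone.

The fallback separates acylation from enolate formation. It sets out from 9 and 11. Acid 9 is converted with CDI and MeNHOMe·HCl into the Weinreb amide F1. The alkyne C–H of F1 is masked with one equivalent of iPrMgCl. Reagent 11 then gives the alkynyl ketone F2 through a chelate that releases no ketone until work-up. Gold(I)-catalysed Markovnikov hydration in wet dioxane gives the 1,5-diketone F3. Kinetic deprotonation of the methyl group with LiHMDS at −78 °C, followed by MgBr2·OEt2, delivers the keto enolate. The fallback comes back to the route at 13.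

**Step 6.** The 6-exo-dig closure is slower than 5-exo cases. Enol lactone 10 can also hydrolyse or slip to the endocyclic isomer. The fallback sets out from 9. Electrophilic iodolactonisation (I2, NaHCO3, MeCN; anti addition) gives the crystalline (E)-iodomethylidene lactone F4. Palladium-catalysed hydrodeiodination of F4 (Pd(PPh3)4, Bu3SnH) comes back to the route at 10.

**Step 4.** The open-chain β-alkoxy aldehyde can undergo E1cB loss of the acetonide oxygen in K2CO3/MeOH before it is homologated. The fallback sets out from 7. Wittig chloromethylenation with Ph3P=CHCl (from the phosphonium chloride and KOtBu, THF, −78 °C) gives the chloroalkene F5 as an E/Z mixture. Treatment of F5 with n-BuLi (3 equiv) eliminates HCl and comes back to the route at 8.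

## Further compounds

F1 | step 7 | (4R,5R)-N-methoxy-N,2,2-trimethyl-5-(prop-2-yn-1-yl)-1,3-dioxolane-4-carboxamide | C#CC[C@H]1OC(C)(C)O[C@H]1C(=O)N(C)OC
F2 | step 7 | (15E)-1-[(4R,5R)-2,2-dimethyl-5-(prop-2-yn-1-yl)-1,3-dioxolan-4-yl]octadec-15-en-1-one | C#CC[C@H]1OC(C)(C)O[C@H]1C(=O)CCCCCCCCCCCCC/C=C/CC
F3 | step 7 | (15E)-1-[(4R,5R)-2,2-dimethyl-5-(2-oxopropyl)-1,3-dioxolan-4-yl]octadec-15-en-1-one | CC(=O)C[C@H]1OC(C)(C)O[C@H]1C(=O)CCCCCCCCCCCCC/C=C/CC
F4 | step 6 | (3aR,6E,7aR)-6-(iodomethylidene)-2,2-dimethyltetrahydro-4H-[1,3]dioxolo[4,5-c]pyran-4-one | I/C=C1\C[C@H]2OC(C)(C)O[C@H]2C(=O)O1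
F5 | step 4 | [(4S,5R)-5-(3-chloroprop-2-en-1-yl)-2,2-dimethyl-1,3-dioxolan-4-yl]methanol (E/Z mixture) | ClC=CC[C@H]1OC(C)(C)O[C@H]1CO
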